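**Retrosynthetic overview**
1. The C1 senecioate, the C2 and C9 acetates and the C14 alcohol are traced back to a trans-fused decalin keto ester with C1/C2 silyl ethers, a C9 ketone and a C14 methyl ester.
2. Key disconnection: ring A is opened at its only alkene, the trisubstituted C3=C4 bond that carries the C15 methyl and lies between the C2 carbinol and the ring-fusion carbon C5. This gives a C2 vinyl group and a C5 isopropenyl group held trans-vicinal (C10 arm/C5) on ring B, to be joined by ring-closing metathesis.
3. C10–C1 comes from a Mukaiyama aldol of the C9/C10 silyl enol ether of a ring B β-keto ester with (S)-2-silyloxybut-3-enal (C2 from (S)-but-3-ene-1,2-diol); this sets C10 and C1.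
4. C5–C4 comes from copper-mediated isopropenyl addition trans to C7 on a 2-carbomethoxy enone; C7 comes from rhodium-catalysed asymmetric isopropenyl addition to cyclohexenone.
5. Ring order: ring B is bought as cyclohexenone; ring A is closed by metathesis, then the oxidation levels and acyl groups are adjusted.

Key step: step 11

Remark 1: locants C1–C15 are those of the target (decalin C1–C10; ring A = C1–C5, C10; ring B = C5–C10; C14 on C10; C15 on C4; isopropenyl C11–C13 on C7). The target SMILES corresponds to (1R,2S,5R,7S,9S,10S): trans-fused decalin, with C14, O1 and O2 on one face (α) and H5, the C7 isopropenyl group and O9 on the other (β); on the ring B chair the C7 isopropenyl group and O9 are axial.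
Remark 2: the sense of induction in step 1 is assumed to follow that of aryl and alkenyl transfer to cyclohexenone with the same ligand; the antipodal ligand is used if it does not.

**Step 1**
Reactants: 1 cyclohex-2-en-1-one; 2 potassium isopropenyltrifluoroborate
Product: 3 (S)-3-(prop-1-en-2-yl)cyclohexan-1-one
Conditions: [Rh(cod)2]BF4 (3 mol%), (S)-BINAP, toluene/H2O 4:1, 105 °C
Reagents that add atoms: none
Why: Rhodium-catalysed asymmetric 1,4-addition (Hayashi–Miyaura reaction) of the alkenyltrifluoroborate, in which the (S)-BINAP rhodium isopropenyl complex should add to the enone face that gives the (S)-ketone and so sets C7.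

**Step 2**
Reactants: 3 (S)-3-(prop-1-en-2-yl)cyclohexan-1-one
Product: 4 methyl (4S)-2-oxo-4-(prop-1-en-2-yl)cyclohexane-1-carboxylate (C1 epimers and enol)
Conditions: NaH (2.2 equiv), (MeO)2CO, KH (cat.), THF, reflux; then 1 M HCl
Reagents that add atoms: dimethyl carbonate, COC(=O)OC
Why: Claisen-type C-methoxycarbonylation under equilibrating conditions should place the ester on the α-carbon remote from C7 (the future C10), since the regioisomeric enolate would hold the ester next to the isopropenyl-bearing carbon; C7 is not enolisable.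

**Step 3**
Reactants: 4 methyl (4S)-2-oxo-4-(prop-1-en-2-yl)cyclohexane-1-carboxylate
Product: 7 methyl (4S)-6-oxo-4-(prop-1-en-2-yl)cyclohex-1-ene-1-carboxylate, via selenide 5 (not isolated), via selenoxide 6 (not isolated)
Conditions: NaH, THF, 0 °C; PhSeCl, −78 → 0 °C; crude selenide, 30% H2O2, pyridine, CH2Cl2, 0 °C → rt; used at once
Reagents that add atoms: none
Why: α-Selenenylation of the preformed sodium enolate (which should outcompete the isopropenyl alkene for PhSeCl) followed by selenoxide syn-elimination toward the only β-CH2 gives the C10=C5 alkylidene keto ester.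

**Step 4**
Reactants: 7 methyl (4S)-6-oxo-4-(prop-1-en-2-yl)cyclohex-1-ene-1-carboxylate; 8 isopropenylmagnesium bromide
Product: 9 methyl (4S,6S)-2-oxo-4,6-di(prop-1-en-2-yl)cyclohexane-1-carboxylate (trans-4,6; C1 epimers and enol)
Conditions: CuBr·SMe2 (0.2 equiv), THF, −78 → −40 °C; then 1 M HCl
Reagents that add atoms: none
Why: Copper-catalysed conjugate addition of the Grignard reagent to the doubly activated enone by axial attack on the half-chair with the C7 isopropenyl group equatorial, which should place the new C5 isopropenyl group trans to it as is general for 5-substituted cyclohexenones.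

**Step 5**
Reactants: 9 methyl (4S,6S)-2-oxo-4,6-di(prop-1-en-2-yl)cyclohexane-1-carboxylate
Product: 10 methyl (4S,6R)-4,6-di(prop-1-en-2-yl)-2-[(trimethylsilyl)oxy]cyclohex-1-ene-1-carboxylate
Conditions: TMSOTf, Et3N, CH2Cl2, 0 °C; used crude
Reagents that add atoms: trimethylsilyl trifluoromethanesulfonate, C[Si](C)(C)OS(=O)(=O)C(F)(F)F
Why: O-Silylation under soft enolisation gives the C9=C10 silyl enol ether, because the C10 hydrogen is the only doubly activated proton.

**Step 6**
Reactants: 11 (S)-but-3-ene-1,2-diol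
Product: 12 (S)-1,2-bis[(tert-butyldimethylsilyl)oxy]but-3-ene
Conditions: TBSCl (2.5 equiv), imidazole, DMF, rt
Reagents that add atoms: tert-butyldimethylsilyl chloride, CC(C)(C)[Si](C)(C)Cl
Why: Imidazole-promoted silyl ether formation at both hydroxyls leaves the C2 stereocentre untouched.

**Step 7**
Reactants: 12 (S)-1,2-bis[(tert-butyldimethylsilyl)oxy]but-3-ene
Product: 13 (S)-2-[(tert-butyldimethylsilyl)oxy]but-3-en-1-ol
Conditions: HF·pyridine, pyridine, THF, 0 °C
Reagents that add atoms: none
Why: Selective desilylation, since buffered HF·pyridine cleaves the unhindered primary silyl ether much faster than the secondary allylic one.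

**Step 8**
Reactants: 13 (S)-2-[(tert-butyldimethylsilyl)oxy]but-3-en-1-ol
Product: 14 (S)-2-[(tert-butyldimethylsilyl)oxy]but-3-enal
Conditions: Dess–Martin periodinane, pyridine, CH2Cl2, 0 °C; used at once without chromatography
Reagents that add atoms: none
Why: Dess–Martin oxidation under buffered, non-basic conditions should give the aldehyde without enolisation at C2 or migration of the alkene into conjugation.

**Step 9**
Reactants: 10 methyl (4S,6R)-4,6-di(prop-1-en-2-yl)-2-[(trimethylsilyl)oxy]cyclohex-1-ene-1-carboxylate; 14 (S)-2-[(tert-butyldimethylsilyl)oxy]but-3-enal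
Product: 15 methyl (1R,4S,6R)-1-[(1R,2S)-2-[(tert-butyldimethylsilyl)oxy]-1-hydroxybut-3-en-1-yl]-2-oxo-4,6-di(prop-1-en-2-yl)cyclohexane-1-carboxylate
Conditions: BF3·OEt2 (1.2 equiv), CH2Cl2, −78 °C; then pH 7 buffer
Reagents that add atoms: none
Why: Mukaiyama aldol addition through an open transition state, in which C10 is attacked anti to the C5 isopropenyl group (held pseudoaxial by A1,2 strain with the ester), setting C10, while non-chelating BF3 and the bulky α-silyloxy group enforce Felkin–Anh addition to the aldehyde, setting C1 anti to C2.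

**Step 10**
Reactants: 15 aldol adduct
Product: 16 methyl (1R,4S,6R)-1-[(1R,2S)-2-[(tert-butyldimethylsilyl)oxy]-1-[(triethylsilyl)oxy]but-3-en-1-yl]-2-oxo-4,6-di(prop-1-en-2-yl)cyclohexane-1-carboxylate
Conditions: TESOTf, 2,6-lutidine, CH2Cl2, −78 °C
Reagents that add atoms: triethylsilyl trifluoromethanesulfonate, CC[Si](CC)(CC)OS(=O)(=O)C(F)(F)F
Why: Silyl ether formation with the reactive triflate at low temperature caps the hindered C1 hydroxyl before retro-aldol cleavage of the β-hydroxy ketone can occur.

**Step 11**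
Reactants: 16 ring B keto ester with the C5 isopropenyl group and the C1,C2-bis(silyloxy)butenyl arm on C10
Product: 17 trans-fused decalin keto ester (target numbering): C3=C4 with C15 methyl, C1 OTES, C2 OTBS, C9 ketone, C14 methyl ester on C10, C7 isopropenyl; (1R,2S,5R,7S,10R)
Conditions: second-generation Grubbs catalyst (H2IMes)(PCy3)Cl2Ru=CHPh (5–10 mol%), toluene (0.005 M), 80 °C, argon sparge
Reagents that add atoms: none
Why: Olefin metathesis by [2+2] cycloaddition and cycloreversion through ruthenacyclobutanes: the benzylidene exchanges onto the monosubstituted C2 vinyl group, and the resulting C3 alkylidene adds intramolecularly to the 1,1-disubstituted C5 isopropenyl group, releasing ethylene and forming the trisubstituted C3=C4 bond. The closest known reaction type is ring-closing metathesis of a vinyl group with a 1,1-disubstituted alkene to give 1-methylcyclohexenes beside quaternary carbons. Ring A closes as a six-membered carbocycle from a 1,7-diene annulated onto ring B, which is possible only from the chair in which the C10 arm and the C5 isopropenyl group are both equatorial (C7 isopropenyl and the ester axial) and so gives the trans-fused decalin directly. No stereocentre is formed; C1, C2, C5, C7 and C10 are carried in unchanged. The step needs site selectivity between the two isopropenyl groups and against dimerisation at the vinyl group: the C7 isopropenyl group could only close a strained bridged eight-membered ring, and high dilution with removal of ethylene should favour the intramolecular path.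

**Step 12**
Reactants: 17 trans-fused decalin keto ester
Product: 18 decalin hydroxy ester (target numbering): 9β-OH, C14 methyl ester, C1 OTES, C2 OTBS; (1R,2S,5R,7S,9S,10S)
Conditions: Li(s-Bu)3BH, THF, −78 °C; then H2O
Reagents that add atoms: none
Why: Ketone reduction by a bulky trialkylborohydride should occur by equatorial attack from the α face, because the β face of C9 is blocked by the syn-axial C7 isopropenyl group, giving the axial 9β-alcohol; ester and silyl ethers are inert at −78 °C.

**Step 13**
Reactants: 18 decalin hydroxy ester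
Product: 19 decalin 9,14-diol (target numbering): 9β-OH, C14 CH2OH, C1 OTES, C2 OTBS; (1R,2S,5R,7S,9S,10S)
Conditions: LiAlH4, THF, 0 °C → rt; then H2O
Reagents that add atoms: none
Why: Hydride reduction of the hindered methyl ester to the primary alcohol with LiAlH4, which leaves silyl ethers and unactivated alkenes untouched.

**Step 14**
Reactants: 19 decalin 9,14-diol
Product: 20 C14 tert-butyldiphenylsilyl ether of 19; (1R,2S,5R,7S,9S,10S)
Conditions: TBDPSCl, imidazole, DMAP (cat.), CH2Cl2, 0 °C → rt
Reagents that add atoms: tert-butyldiphenylsilyl chloride, CC(C)(C)[Si](Cl)(c1ccccc1)c1ccccc1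
Why: Silyl ether formation should be selective for the primary C14 hydroxyl, the axial neopentyl C9 hydroxyl being far less reactive toward the bulky chloride.

**Step 15**
Reactants: 20 C14 silyl ether
Product: 21 C9 acetate of 20; (1R,2S,5R,7S,9S,10S)
Conditions: Ac2O, DMAP, Et3N, CH2Cl2, rt → 40 °C
Reagents that add atoms: acetic anhydride, CC(=O)OC(C)=O
Why: DMAP-catalysed acylation through the N-acetylpyridinium ion is reactive enough for the hindered axial C9 hydroxyl, the only free hydroxyl present.

**Step 16**
Reactants: 21 C9 acetate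
Product: 22 C1 alcohol (target numbering): C1 OH, C2 OTBS, C9 OAc, C14 OTBDPS; (1R,2S,5R,7S,9S,10R)
Conditions: PPTS (cat.), MeOH/CH2Cl2, 0 °C → rt
Reagents that add atoms: none
Why: Acid-catalysed methanolysis of silyl ethers removes the triethylsilyl group, which is far more labile than the tert-butyldimethylsilyl and tert-butyldiphenylsilyl ethers, and leaves the acetate intact.

**Step 17**
Reactants: 22 C1 alcohol; 23 3-methylbut-2-enoic acid (senecioic acid)
Product: 25 C1 senecioate (target numbering): C1 O-senecioyl, C2 OTBS, C9 OAc, C14 OTBDPS; (1R,2S,5R,7S,9S,10S), via mixed anhydride 24 (not isolated)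
Conditions: 23, 2,4,6-Cl3C6H2COCl, Et3N, THF, rt; then 22, DMAP, toluene, rt → 60 °C
Reagents that add atoms: none
Why: Yamaguchi esterification, in which the mixed anhydride and DMAP give an acylpyridinium ion strong enough for the hindered C1 hydroxyl without passing through a vinylketene, so the double bond should stay conjugated.

**Step 18**
Reactants: 25 C1 senecioate
Product: 26 C2 alcohol (target numbering): C1 O-senecioyl, C2 OH, C9 OAc, C14 OTBDPS; (1R,2S,5R,7S,9S,10S)
Conditions: 48% aq. HF/MeCN (1:19), 0 °C
Reagents that add atoms: none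
Why: Acidic fluoride desilylation cleaves the secondary tert-butyldimethylsilyl ether much faster than the tert-butyldiphenylsilyl ether, and the acidic medium disfavours 1,2-acyl migration.

**Step 19**
Reactants: 26 C2 alcohol
Product: 27 C14 silyl ether of the target: C1 O-senecioyl, C2 OAc, C9 OAc, C14 OTBDPS; (1R,2S,5R,7S,9S,10S)
Conditions: Ac2O, pyridine, DMAP (cat.), CH2Cl2, 0 °C
Reagents that add atoms: acetic anhydride, CC(=O)OC(C)=O
Why: DMAP-catalysed acetylation of the unhindered allylic C2 hydroxyl is fast at 0 °C and should outrun migration of the C1 senecioyl group.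

**Step 20**
Reactants: 27 C14 silyl ether of the target
Product: 28 CNP0320218.1, (1R,2S,5R,7S,9S,10S)-2,9-diacetoxy-14-hydroxy-1-(3-methylbut-2-enoyloxy) trans-decalin with C3=C4 and C7 isopropenyl (target numbering)
Conditions: HF·pyridine, pyridine, THF, 0 °C → rt; NaHCO3 work-up kept brief
Reagents that add atoms: none
Why: Fluoride-mediated desilylation of the primary silyl ether under mildly acidic conditions, chosen because a basic fluoride source could move the senecioyl group from O1 to the neighbouring O14.

**Compound list**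
1 | cyclohex-2-en-1-one | O=C1C=CCCC1 | starting material
2 | potassium isopropenyltrifluoroborate | [K+].C=C(C)[B-](F)(F)F | starting material
3 | (S)-3-(prop-1-en-2-yl)cyclohexan-1-one | C=C(C)[C@@H]1CC(=O)CCC1 | intermediate
4 | methyl (4S)-2-oxo-4-(prop-1-en-2-yl)cyclohexane-1-carboxylate | C=C(C)[C@@H]1CC(=O)C(C(=O)OC)CC1 | intermediate
5 | methyl (4S)-2-oxo-1-(phenylselanyl)-4-(prop-1-en-2-yl)cyclohexane-1-carboxylate (selenide) | C=C(C)[C@@H]1CC(=O)C(C(=O)OC)([Se]c2ccccc2)CC1 | intermediate
6 | methyl (4S)-2-oxo-1-(phenylseleninyl)-4-(prop-1-en-2-yl)cyclohexane-1-carboxylate (selenoxide) | C=C(C)[C@@H]1CC(=O)C(C(=O)OC)([Se](=O)c2ccccc2)CC1 | intermediate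
7 | methyl (4S)-6-oxo-4-(prop-1-en-2-yl)cyclohex-1-ene-1-carboxylate | C=C(C)[C@@H]1CC(=O)C(C(=O)OC)=CC1 | intermediate
8 | isopropenylmagnesium bromide | C=C(C)[Mg]Br | starting material
9 | methyl (4S,6S)-2-oxo-4,6-di(prop-1-en-2-yl)cyclohexane-1-carboxylate | C=C(C)[C@@H]1CC(=O)C(C(=O)OC)[C@H](C1)C(C)=C | intermediate
10 | methyl (4S,6R)-4,6-di(prop-1-en-2-yl)-2-[(trimethylsilyl)oxy]cyclohex-1-ene-1-carboxylate | C=C(C)[C@@H]1CC(O[Si](C)(C)C)=C(C(=O)OC)[C@H](C1)C(C)=C | intermediate
11 | (S)-but-3-ene-1,2-diol | C=C[C@H](O)CO | starting material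
12 | (S)-1,2-bis[(tert-butyldimethylsilyl)oxy]but-3-ene | C=C[C@H](O[Si](C)(C)C(C)(C)C)CO[Si](C)(C)C(C)(C)C | intermediate
13 | (S)-2-[(tert-butyldimethylsilyl)oxy]but-3-en-1-ol | C=C[C@H](O[Si](C)(C)C(C)(C)C)CO | intermediate
14 | (S)-2-[(tert-butyldimethylsilyl)oxy]but-3-enal | C=C[C@H](O[Si](C)(C)C(C)(C)C)C=O | intermediate
15 | methyl (1R,4S,6R)-1-[(1R,2S)-2-[(tert-butyldimethylsilyl)oxy]-1-hydroxybut-3-en-1-yl]-2-oxo-4,6-di(prop-1-en-2-yl)cyclohexane-1-carboxylate | C=C(C)[C@@H]1CC(=O)[C@@]([C@@H](O)[C@@H](O[Si](C)(C)C(C)(C)C)C=C)(C(=O)OC)[C@H](C1)C(C)=C | intermediate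
16 | methyl (1R,4S,6R)-1-[(1R,2S)-2-[(tert-butyldimethylsilyl)oxy]-1-[(triethylsilyl)oxy]but-3-en-1-yl]-2-oxo-4,6-di(prop-1-en-2-yl)cyclohexane-1-carboxylate | C=C(C)[C@@H]1CC(=O)[C@@]([C@@H](O[Si](CC)(CC)CC)[C@@H](O[Si](C)(C)C(C)(C)C)C=C)(C(=O)OC)[C@H](C1)C(C)=C | intermediate
17 | trans-decalin keto ester, (1R,2S,5R,7S,10R): C3=C4, C1 OTES, C2 OTBS, C9 ketone, C14 methyl ester | C=C(C)[C@@H]1CC(=O)[C@@]2(C(=O)OC)[C@H](C1)C(C)=C[C@H](O[Si](C)(C)C(C)(C)C)[C@@H]2O[Si](CC)(CC)CC | intermediate
18 | decalin hydroxy ester, (1R,2S,5R,7S,9S,10S): 9β-OH, C14 methyl ester | C=C(C)[C@@H]1C[C@H](O)[C@@]2(C(=O)OC)[C@H](C1)C(C)=C[C@H](O[Si](C)(C)C(C)(C)C)[C@@H]2O[Si](CC)(CC)CC | intermediate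
19 | decalin 9,14-diol, (1R,2S,5R,7S,9S,10S) | C=C(C)[C@@H]1C[C@H](O)[C@@]2(CO)[C@H](C1)C(C)=C[C@H](O[Si](C)(C)C(C)(C)C)[C@@H]2O[Si](CC)(CC)CC | intermediate
20 | C14 tert-butyldiphenylsilyl ether, (1R,2S,5R,7S,9S,10S) | C=C(C)[C@@H]1C[C@H](O)[C@@]2(CO[Si](c3ccccc3)(c3ccccc3)C(C)(C)C)[C@H](C1)C(C)=C[C@H](O[Si](C)(C)C(C)(C)C)[C@@H]2O[Si](CC)(CC)CC | intermediate
21 | C9 acetate, (1R,2S,5R,7S,9S,10S) | C=C(C)[C@@H]1C[C@H](OC(C)=O)[C@@]2(CO[Si](c3ccccc3)(c3ccccc3)C(C)(C)C)[C@H](C1)C(C)=C[C@H](O[Si](C)(C)C(C)(C)C)[C@@H]2O[Si](CC)(CC)CC | intermediate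
22 | C1 alcohol, (1R,2S,5R,7S,9S,10R): C2 OTBS, C9 OAc, C14 OTBDPS | C=C(C)[C@@H]1C[C@H](OC(C)=O)[C@@]2(CO[Si](c3ccccc3)(c3ccccc3)C(C)(C)C)[C@H](C1)C(C)=C[C@H](O[Si](C)(C)C(C)(C)C)[C@@H]2O | intermediate
23 | 3-methylbut-2-enoic acid | CC(C)=CC(=O)O | starting material
24 | 3-methylbut-2-enoic 2,4,6-trichlorobenzoic anhydride | CC(C)=CC(=O)OC(=O)c1c(Cl)cc(Cl)cc1Cl | intermediate
25 | C1 senecioate, (1R,2S,5R,7S,9S,10S): C2 OTBS, C9 OAc, C14 OTBDPS | C=C(C)[C@@H]1C[C@H](OC(C)=O)[C@@]2(CO[Si](c3ccccc3)(c3ccccc3)C(C)(C)C)[C@H](C1)C(C)=C[C@H](O[Si](C)(C)C(C)(C)C)[C@@H]2OC(=O)C=C(C)C | intermediate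
26 | C2 alcohol, (1R,2S,5R,7S,9S,10S): C1 O-senecioyl, C9 OAc, C14 OTBDPS | C=C(C)[C@@H]1C[C@H](OC(C)=O)[C@@]2(CO[Si](c3ccccc3)(c3ccccc3)C(C)(C)C)[C@H](C1)C(C)=C[C@H](O)[C@@H]2OC(=O)C=C(C)C | intermediate
27 | C14 tert-butyldiphenylsilyl ether of the target, (1R,2S,5R,7S,9S,10S) | C=C(C)[C@@H]1C[C@H](OC(C)=O)[C@@]2(CO[Si](c3ccccc3)(c3ccccc3)C(C)(C)C)[C@H](C1)C(C)=C[C@H](OC(C)=O)[C@@H]2OC(=O)C=C(C)C | intermediate
28 | CNP0320218.1, (1R,2S,5R,7S,9S,10S) | C=C(C)[C@@H]1C[C@H](OC(C)=O)[C@@]2(CO)[C@H](C1)C(C)=C[C@H](OC(C)=O)[C@@H]2OC(=O)C=C(C)C | target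

**Step count**
Total: 20 steps. Longest linear sequence: 17 steps (steps 1–5 and 9–20); the aldehyde branch is steps 6–8.

**Steps most likely to fail**

Step 9 (aldol). Bond formation at the fully substituted, ester-deactivated C10 enol ether may be slow. The Lewis acid then has time to move the aldehyde double bond into conjugation or to start carbonyl-ene reaction at the isopropenyl groups, the adduct may revert by retro-aldol, and the relative topicity of the two independently biased faces may be mismatched and erode C1 control. Fallback, setting out from 9 and returning at 15: the C10–C1 bond is made with formaldehyde and C2–C3 is added afterwards under reagent control. Keto ester 9 is hydroxymethylated (37% aq. HCHO, KHCO3, THF, rt), anti to the C5 isopropenyl group, to give the hydroxymethyl keto ester F1. Dess–Martin oxidation gives the non-enolisable formyl keto ester F2. Chemoselective allylboration of the aldehyde with [(E)-3-(1,3,2-dioxaborinan-2-yl)allyl]di(isopinocampheyl)borane (the Ipc antipode chosen for 1R,2S; −78 °C, then NaBO3 oxidation) should give the anti-1,2-diol F3. Silylation of the less hindered allylic C2 hydroxyl (TBSCl, imidazole, DMF, 0 °C) then gives 15.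

Step 11 (ring-closing metathesis). The C3 alkylidene may close slowly onto the hindered C5 isopropenyl group because of the two bulky silyl ethers beside the vinyl group, so that dimerisation at the vinyl group or chelation of ruthenium by the C9/C14 carbonyls takes over. Fallback, setting out from 15 and returning at 17: the ring is closed on the unprotected diol, where a free allylic hydroxyl is known to speed carbene formation and the steric load is smaller. The silyl ether of 15 is cleaved (HF·pyridine, THF) to the monocyclic anti-diol F3. Metathesis with the same catalyst should give the decalin diol F4. The allylic C2 hydroxyl is silylated selectively (TBSCl, imidazole) to the decalin C2 silyl ether F5, and TESOTf/2,6-lutidine at C1 gives 17.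

Step 12 (C9 reduction). Facial selectivity of hydride delivery may be poor, since the α face is also hindered by the axial C14 ester and the nearby C1 silyl ether. Fallback, setting out from 17 and returning at 19: the hydride is delivered intramolecularly from O14. LiAlH4 reduces ketone and ester of 17 to the C9-epimeric diol mixture F6. Dess–Martin oxidation of both hydroxyls gives the keto aldehyde F7. Me4NBH(OAc)3 in AcOH/MeCN at −20 °C reduces the aldehyde first, and the new C14 alkoxyborohydride then delivers hydride to C9 from the α face (directed reduction of the Evans–Saksena type). This can only give the 9β-alcohol 19.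

Further compounds
F1 | step 9 | methyl 1-(hydroxymethyl)-2-oxo-4,6-di(prop-1-en-2-yl)cyclohexane-1-carboxylate, CH2OH trans to the C5 isopropenyl group | C=C(C)[C@@H]1CC(=O)[C@@](CO)(C(=O)OC)[C@H](C1)C(C)=C
F2 | step 9 | methyl 1-formyl-2-oxo-4,6-di(prop-1-en-2-yl)cyclohexane-1-carboxylate | C=C(C)[C@@H]1CC(=O)[C@@](C=O)(C(=O)OC)[C@H](C1)C(C)=C
F3 | step 9 | methyl 1-[(1R,2S)-1,2-dihydroxybut-3-en-1-yl]-2-oxo-4,6-di(prop-1-en-2-yl)cyclohexane-1-carboxylate | C=C(C)[C@@H]1CC(=O)[C@@]([C@@H](O)[C@@H](O)C=C)(C(=O)OC)[C@H](C1)C(C)=C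
F4 | step 11 | trans-decalin keto ester with free C1 and C2 hydroxyls | C=C(C)[C@@H]1CC(=O)[C@@]2(C(=O)OC)[C@H](C1)C(C)=C[C@H](O)[C@@H]2O
F5 | step 11 | trans-decalin keto ester with C2 OTBS and free C1 hydroxyl | C=C(C)[C@@H]1CC(=O)[C@@]2(C(=O)OC)[C@H](C1)C(C)=C[C@H](O[Si](C)(C)C(C)(C)C)[C@@H]2O
F6 | step 12 | decalin 9,14-diol as C9 epimer mixture, C1 OTES, C2 OTBS | C=C(C)[C@@H]1CC(O)[C@@]2(CO)[C@H](C1)C(C)=C[C@H](O[Si](C)(C)C(C)(C)C)[C@@H]2O[Si](CC)(CC)CC
F7 | step 12 | decalin C9 ketone C14 aldehyde, C1 OTES, C2 OTBS | C=C(C)[C@@H]1CC(=O)[C@@]2(C=O)[C@H](C1)C(C)=C[C@H](O[Si](C)(C)C(C)(C)C)[C@@H]2O[Si](CC)(CC)CC
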